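**Retrosynthetic overview**
1. The furanone (tetronic acid) ring is the only ring built and is closed last, together with the (5E)-ylidene C=C, by a one-flask olefination/Dieckmann reaction of aldehyde 18 with the new phosphonate 23; the furan ring is bought.
2. The (7E,9Z)-diene comes from a Suzuki coupling of (E)-alkenylboronate 7 with (Z)-alkenyl iodide 16 (geometries from cross-metathesis and from syn-carbocupration of propyne).
3. The central CH2–CH2 bond (C3–C4 of alcohol 5) is made by a visible-light nickel/iridium decarboxylative C(sp3)–C(sp3) coupling of acid 3 with bromo alcohol 4.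
4. Both stereocentres are bought: C6 of 5 from (S)-β-citronellene 1, C2 of 5 from (S)-3-bromo-2-methylpropan-1-ol 4; no stereocentre is created in the route.
5. Iodide 16 comes from 3-bromofuran, oxetane and propyne.

Assumption: both antipodes of β-citronellene and of 3-bromo-2-methylpropan-1-ol are catalogue compounds, and the (S) forms are bought.

**Step 1**
Reactants: 1 (3S)-3,7-dimethylocta-1,6-diene [(S)-β-citronellene]
Product: 3 (4S)-4-methylhex-5-enoic acid, via (4S)-4-methylhex-5-enal 2 (not isolated)
Conditions: O3 (1.0 equiv, metered), MeCN/H2O 9:1, 0 °C; then NaClO2, NaH2PO4, 0 °C → rt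
Reagents that add atoms: ozone, [O-][O+]=O; sodium chlorite, [Na+].[O-]Cl=O
Why: Ozone cleaves the electron-rich trisubstituted alkene much faster than the vinyl group, water traps the carbonyl oxide so that aldehyde 2 is released directly, and chlorite (Pinnick oxidation, with the H2O2 formed in situ scavenging HOCl) gives the acid without touching the stereocentre.

**Step 2**
Reactants: 3 (4S)-4-methylhex-5-enoic acid; 4 (2S)-3-bromo-2-methylpropan-1-ol
Product: 5 (2R,6S)-2,6-dimethyloct-7-en-1-ol
Conditions: Ir[dF(CF3)ppy]2(dtbbpy)PF6 (2 mol%), NiCl2·glyme (10 mol%), 4,4'-dimethoxy-2,2'-bipyridine (10 mol%), K2CO3, H2O (20 equiv), MeCN, blue LEDs (450 nm), 25 °C; 3 in 1.5-fold excess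
Reagents that add atoms: none
Why: Metallaphotoredox decarboxylative C(sp3)–C(sp3) cross-coupling, in which the photoexcited iridium complex oxidises the carboxylate of 3, CO2 is lost, and the primary radical is captured by the nickel bipyridine catalyst that has inserted into the C–Br bond of 4, reductive elimination then forming C3–C4 of 5; neither stereocentre is a reacting carbon, so both bought centres are carried through (C2 is R only because the CIP priorities change).

**Step 3**
Reactants: 5 (2R,6S)-2,6-dimethyloct-7-en-1-ol; 6 4,4,5,5-tetramethyl-2-vinyl-1,3,2-dioxaborolane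
Product: 7 (2R,6S,7E)-2,6-dimethyl-8-(4,4,5,5-tetramethyl-1,3,2-dioxaborolan-2-yl)oct-7-en-1-ol
Conditions: second-generation Grubbs catalyst RuCl2(H2IMes)(PCy3)(=CHPh) (5 mol%), 6 (3 equiv), CH2Cl2, 40 °C
Reagents that add atoms: none
Why: Olefin cross-metathesis of a terminal alkene with vinyl pinacolboronate gives the (E)-alkenylboronate, the allylic methyl branch reinforcing E selectivity, and the free alcohol is tolerated.

**Step 4**
Reactants: 8 3-bromofuran; 9 oxetane
Product: 11 3-(furan-3-yl)propan-1-ol, via furan-3-yllithium 10 (not isolated)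
Conditions: n-BuLi, THF, −78 °C; then 9, BF3·OEt2, −78 °C; aq. NH4Cl
Reagents that add atoms: none
Why: Bromine–lithium exchange gives furan-3-yllithium, which keeps its position at −78 °C and opens the BF3-activated oxetane by SN2 attack to give the three-carbon alcohol.

**Step 5**
Reactants: 11 3-(furan-3-yl)propan-1-ol
Product: 12 3-(3-bromopropyl)furan
Conditions: CBr4, PPh3, CH2Cl2, 0 °C
Reagents that add atoms: carbon tetrabromide, BrC(Br)(Br)Br
Why: Appel bromination of a primary alcohol under neutral conditions that the furan tolerates.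

**Step 6**
Reactants: 12 3-(3-bromopropyl)furan; 13 propyne
Product: 16 3-[(4Z)-5-iodo-4-methylpent-4-en-1-yl]furan, via [3-(furan-3-yl)propyl]magnesium bromide 14 (not isolated), via [(1Z)-5-(furan-3-yl)-2-methylpent-1-en-1-yl]copper 15 (not isolated)
Conditions: Mg, Et2O, reflux; CuBr·SMe2 (1.0 equiv), Et2O/Me2S, −45 °C; 13, −25 °C, 2 h; I2, THF, −45 → 0 °C
Reagents that add atoms: iodine, II
Why: Normant carbocupration, in which the alkylcopper adds syn across propyne with the alkyl group on the internal carbon, and iodinolysis of the alkenylcopper with retention gives the (Z)-iodide (chain cis to iodine).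

**Step 7**
Reactants: 7 (2R,6S,7E)-2,6-dimethyl-8-(4,4,5,5-tetramethyl-1,3,2-dioxaborolan-2-yl)oct-7-en-1-ol; 16 3-[(4Z)-5-iodo-4-methylpent-4-en-1-yl]furan
Product: 17 (2R,6S,7E,9Z)-13-(furan-3-yl)-2,6,10-trimethyltrideca-7,9-dien-1-ol
Conditions: Pd(dppf)Cl2 (5 mol%), K3PO4 (3 equiv), THF/H2O 5:1, 45 °C
Reagents that add atoms: none
Why: Suzuki–Miyaura coupling proceeds with retention of configuration at both alkenyl partners, so the 7E and 9Z geometries set in steps 3 and 6 are transferred to the diene; the hydroxyl group and the furan are tolerated.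

**Step 8**
Reactants: 17 (2R,6S,7E,9Z)-13-(furan-3-yl)-2,6,10-trimethyltrideca-7,9-dien-1-ol
Product: 18 (2R,6S,7E,9Z)-13-(furan-3-yl)-2,6,10-trimethyltrideca-7,9-dienal
Conditions: Dess–Martin periodinane, pyridine, CH2Cl2, 0 °C → rt; used crude at once
Reagents that add atoms: none
Why: Dess–Martin oxidation converts the primary alcohol to the aldehyde under buffered conditions that do not epimerise the α-methyl centre or affect diene and furan.

**Step 9**
Reactants: 19 diphenyl phosphite; 20 ethyl glyoxylate; 21 propanoyl chloride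
Product: 23 ethyl 2-(diphenoxyphosphoryl)-2-(propanoyloxy)acetate, via ethyl 2-(diphenoxyphosphoryl)-2-hydroxyacetate 22 (not isolated)
Conditions: Et3N (5 mol%), CH2Cl2, 0 °C; then pyridine, 21, DMAP (5 mol%), 0 °C → rt
Reagents that add atoms: none
Why: Pudovik addition of the P–H bond to the aldehyde carbonyl of 20 followed by O-acylation of the hydroxy phosphonate before it can rearrange; 23 is racemic at a carbon that becomes sp2 in step 10.

**Step 10**
Reactants: 18 (2R,6S,7E,9Z)-13-(furan-3-yl)-2,6,10-trimethyltrideca-7,9-dienal; 23 ethyl 2-(diphenoxyphosphoryl)-2-(propanoyloxy)acetate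
Product: 25 (5E)-5-[(2R,6S,7E,9Z)-13-(furan-3-yl)-2,6,10-trimethyltrideca-7,9-dien-1-ylidene]-4-hydroxy-3-methylfuran-2(5H)-one, via ethyl (2E,4R,8S,9E,11Z)-15-(furan-3-yl)-4,8,12-trimethyl-2-(propanoyloxy)pentadeca-2,9,11-trienoate 24 (not isolated)
Conditions: 23 (1.1 equiv), NaN(SiMe3)2 (1.1 equiv), THF, −78 °C; 18, −78 → −30 °C; then NaN(SiMe3)2 (2.2 equiv), −78 → 0 °C; 1 M HCl to pH 3, 0 °C; dark
Reagents that add atoms: none
Why: Proposed new method: 23 is a new Ando-type (diaryl) 2-acyloxy-2-phosphonoacetate; as with Ando and Still–Gennari reagents, the electron-poor phosphorus should make collapse of the first-formed aldehyde adduct faster than its reversal, so the kinetic alkene carries the aldehyde residue cis to the ester, which here is the (2E)-enol propanoate 24 (chain trans to the enol oxygen); the extra base then deprotonates the propanoyl CH2, the enolate closes 5-exo-trig onto the neighbouring ester carbonyl and ethoxide leaves (Dieckmann/Lacey-type cyclisation) without touching the C=C, so the E geometry is carried into the ylidene tetronate while the furanone ring and its exocyclic double bond are made in one flask; the closest known reaction types are the Ando Z-selective Horner–Wadsworth–Emmons olefination, olefinations with dialkyl 2-acyloxy-2-phosphonoacetates, and Dieckmann cyclisation of 2-acyloxy esters to tetronic acids; the α-centre of 18 meets only a stabilised phosphonate anion at −78 °C and should not epimerise.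

**Compound list**
1 | (3S)-3,7-dimethylocta-1,6-diene [(S)-β-citronellene] | C=C[C@@H](C)CCC=C(C)C | starting material
2 | (4S)-4-methylhex-5-enal | C=C[C@@H](C)CCC=O | intermediate
3 | (4S)-4-methylhex-5-enoic acid | C=C[C@@H](C)CCC(=O)O | intermediate
4 | (2S)-3-bromo-2-methylpropan-1-ol | OC[C@H](C)CBr | starting material
5 | (2R,6S)-2,6-dimethyloct-7-en-1-ol | OC[C@H](C)CCC[C@H](C)C=C | intermediate
6 | 4,4,5,5-tetramethyl-2-vinyl-1,3,2-dioxaborolane | C=CB1OC(C)(C)C(C)(C)O1 | starting material
7 | (2R,6S,7E)-2,6-dimethyl-8-(4,4,5,5-tetramethyl-1,3,2-dioxaborolan-2-yl)oct-7-en-1-ol | OC[C@H](C)CCC[C@H](C)/C=C/B1OC(C)(C)C(C)(C)O1 | intermediate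
8 | 3-bromofuran | Brc1ccoc1 | starting material
9 | oxetane | C1COC1 | starting material
10 | furan-3-yllithium | [Li]c1ccoc1 | intermediate
11 | 3-(furan-3-yl)propan-1-ol | OCCCc1ccoc1 | intermediate
12 | 3-(3-bromopropyl)furan | BrCCCc1ccoc1 | intermediate
13 | propyne | CC#C | starting material
14 | [3-(furan-3-yl)propyl]magnesium bromide | Br[Mg]CCCc1ccoc1 | intermediate
15 | [(1Z)-5-(furan-3-yl)-2-methylpent-1-en-1-yl]copper | [Cu]/C=C(/C)CCCc1ccoc1 | intermediate
16 | 3-[(4Z)-5-iodo-4-methylpent-4-en-1-yl]furan | I/C=C(/C)CCCc1ccoc1 | intermediate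
17 | (2R,6S,7E,9Z)-13-(furan-3-yl)-2,6,10-trimethyltrideca-7,9-dien-1-ol | OC[C@H](C)CCC[C@H](C)/C=C/C=C(/C)CCCc1ccoc1 | intermediate
18 | (2R,6S,7E,9Z)-13-(furan-3-yl)-2,6,10-trimethyltrideca-7,9-dienal | O=C[C@H](C)CCC[C@H](C)/C=C/C=C(/C)CCCc1ccoc1 | intermediate
19 | diphenyl phosphite | O=[PH](Oc1ccccc1)Oc1ccccc1 | starting material
20 | ethyl glyoxylate | CCOC(=O)C=O | starting material
21 | propanoyl chloride | CCC(=O)Cl | starting material
22 | ethyl 2-(diphenoxyphosphoryl)-2-hydroxyacetate | CCOC(=O)C(O)P(=O)(Oc1ccccc1)Oc1ccccc1 | intermediate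
23 | ethyl 2-(diphenoxyphosphoryl)-2-(propanoyloxy)acetate | CCOC(=O)C(OC(=O)CC)P(=O)(Oc1ccccc1)Oc1ccccc1 | intermediate
24 | ethyl (2E,4R,8S,9E,11Z)-15-(furan-3-yl)-4,8,12-trimethyl-2-(propanoyloxy)pentadeca-2,9,11-trienoate | CCOC(=O)/C(OC(=O)CC)=C\[C@H](C)CCC[C@H](C)/C=C/C=C(/C)CCCc1ccoc1 | intermediate
25 | (5E)-5-[(2R,6S,7E,9Z)-13-(furan-3-yl)-2,6,10-trimethyltrideca-7,9-dien-1-ylidene]-4-hydroxy-3-methylfuran-2(5H)-one | CC1=C(O)/C(=C\[C@H](C)CCC[C@H](C)/C=C/C=C(/C)CCCc2ccoc2)OC1=O | target

**Step count**
Total: 10 steps. Longest linear sequence: 6 steps (1 → 2 → 3 → 7 → 8 → 10).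

**Steps most likely to fail, with fallbacks**

Step 10 (the proposed new step). The risks are an insufficient E:Z ratio in the olefination, deprotonation at C4 of 24 instead of the propanoyl CH2 (epimerisation), and loss of methylketene from the enol ester enolate; any (5Z) isomer would have to be removed by reversed-phase HPLC in the dark. The fallback uses known chemistry, sets out from aldehyde 18 and comes back at 25. Aldehyde 18 is added at −78 °C to the C5 lithium enolate (LiN(i-Pr)2, THF) of 3-methyl-4-(prop-2-en-1-yloxy)furan-2(5H)-one F1, itself made from 3-methyltetronic acid by Mitsunobu O-allylation. This gives the aldol adducts 5-[(2R,6S,7E,9Z)-13-(furan-3-yl)-1-hydroxy-2,6,10-trimethyltrideca-7,9-dien-1-yl]-3-methyl-4-(prop-2-en-1-yloxy)furan-2(5H)-one F2, which are separated by chromatography into the two relative series at the ring carbon and the carbinol carbon. Each series is dehydrated stereospecifically, one by anti elimination (PPh3, diethyl azodicarboxylate) and the other by syn elimination (Burgess reagent), the pairing being assigned by NOE on the products. Both converge on (5E)-5-[(2R,6S,7E,9Z)-13-(furan-3-yl)-2,6,10-trimethyltrideca-7,9-dien-1-ylidene]-3-methyl-4-(prop-2-en-1-yloxy)furan-2(5H)-one F3. The allyl group is then removed under neutral conditions with Pd(PPh3)4 and morpholine to give 25.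

Step 2. Unactivated primary acids are the weakest substrates for the photoredox decarboxylation. Possible side reactions are O-alkylation of the carboxylate by 4 and nickel hydride chemistry (alkene migration in the vinyl group, or erosion of the centre β to nickel); the diastereomeric purity of 5 must be checked by GC or 13C NMR. The fallback sets out from acid 3 and comes back at alcohol 5. Acid 3 is co-electrolysed (mixed Kolbe electrolysis, Pt electrodes, MeOH, about 5% neutralised with KOH, high current density, 40 °C) with a three-fold excess of (3R)-4-methoxy-3-methyl-4-oxobutanoic acid F4. F4 is obtained from purchased dimethyl (2R)-2-methylbutanedioate by half-saponification of the unbranched ester (1 equiv KOH, MeOH, 0 °C). The cross product methyl (2R,6S)-2,6-dimethyloct-7-enoate F5 is separated from the two symmetrical dimers by distillation and chromatography, and LiAlH4 in Et2O reduces it to 5.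

Step 1. Over-ozonolysis of the vinyl group and loss of the volatile C7 products can lower the yield. The fallback sets out from diene 1 and comes back at aldehyde 2, which is then oxidised to 3 as in the second half of step 1. mCPBA (1.0 equiv, CH2Cl2, 0 °C) epoxidises only the trisubstituted alkene to give 2,2-dimethyl-3-[(3S)-3-methylpent-4-en-1-yl]oxirane F6 (both epimers at the oxirane carbon). HIO4 in aqueous THF cleaves F6 to 2, which is now isolated and oxidised with NaClO2, NaH2PO4 and 2-methyl-2-butene in t-BuOH/H2O.

**Further compounds**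
F1 | step 10 | 3-methyl-4-(prop-2-en-1-yloxy)furan-2(5H)-one | CC1=C(OCC=C)COC1=O
F2 | step 10 | 5-[(2R,6S,7E,9Z)-13-(furan-3-yl)-1-hydroxy-2,6,10-trimethyltrideca-7,9-dien-1-yl]-3-methyl-4-(prop-2-en-1-yloxy)furan-2(5H)-one (mixture at the ring carbon and the carbinol carbon) | CC1=C(OCC=C)C(C(O)[C@H](C)CCC[C@H](C)/C=C/C=C(/C)CCCc2ccoc2)OC1=O
F3 | step 10 | (5E)-5-[(2R,6S,7E,9Z)-13-(furan-3-yl)-2,6,10-trimethyltrideca-7,9-dien-1-ylidene]-3-methyl-4-(prop-2-en-1-yloxy)furan-2(5H)-one | CC1=C(OCC=C)/C(=C\[C@H](C)CCC[C@H](C)/C=C/C=C(/C)CCCc2ccoc2)OC1=O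
F4 | step 2 | (3R)-4-methoxy-3-methyl-4-oxobutanoic acid | COC(=O)[C@H](C)CC(=O)O
F5 | step 2 | methyl (2R,6S)-2,6-dimethyloct-7-enoate | COC(=O)[C@H](C)CCC[C@H](C)C=C
F6 | step 1 | 2,2-dimethyl-3-[(3S)-3-methylpent-4-en-1-yl]oxirane | C=C[C@@H](C)CCC1OC1(C)C
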